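The slowness after the first minute caught my eye first: in the autumn run, left-handed product formed 4.75 times faster up to the first reading than between the last two, a reading with its scatter.

| setting | spring | autumn | midnight | flask |
|---|---|---|---|---|
| left-handed substrate | 0.12 M | 0.12 M | 0.12 M | 0.12 M |
| right-handed substrate | 0.12 M | 0.12 M | 0.12 M | 0.12 M |
| reagent | 0.40 equiv | 0.90 equiv | 0.60 equiv | 0.600 equiv |
| free catalyst | 0.05 mol% | 0.05 mol% | 0.05 mol% | 0.05 mol% |
| impurity | 31 µM | 31 µM | 31 µM | 31 µM |
| added ligand | 0.23 mM | 0.23 mM | 0.35 mM | 0.23 mM |
| remark | run made earlier | run made earlier | run made earlier |  |

- spring (time / min: left-handed product / %, left-handed substrate / %): 0.667: 3.7, 46.6; 1.33: 5.6, 44.3; 2.00: 6.2, 43.5; 2.50: 7.9, 42.8; 3.00: 8.1, 41.6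
- autumn (time / min: left-handed product / %, left-handed substrate / %): 0.250: 4.2, 45.9; 0.500: 5.3, 43.6; 0.833: 7.9, 41.5; 1.50: 12.1, 37.8; 3.00: 17.4, 33.1
- midnight (time / min: left-handed product / %, left-handed substrate / %): 0.250: 2.6, 46.8; 0.833: 5.0, 44.7; 1.33: 6.9, 43.0; 2.50: 9.7, 39.9; 3.00: 11.6, 39.8

(readings scatter by 0.5 percentage points)

- free catalyst is single-handed; left-handed substrate and right-handed substrate are mirror images of each other, charged as a racemate, each of them at the stated concentration
- the numbers in the tables scatter by 0.5 percentage points (one standard deviation)
- candidate steps: reagent + free catalyst + right-handed substrate -> free catalyst + right-handed product; reagent + free catalyst + left-handed substrate -> free catalyst + left-handed product; free catalyst + added ligand <-> idle complex; free catalyst + impurity -> spent catalyst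
- no earlier run changes the charge of free catalyst; that part of a forecast is a guess

1. apparent order in free catalyst when 10% of the left-handed substrate and right-handed substrate together are converted (percent change of the rate of making left-handed product for one percent more free catalyst charged)
2. apparent order in reagent when 10% of the left-handed substrate and right-handed substrate together are converted (percent change of the rate of making left-handed product for one percent more reagent charged)

My first estimate for reagent compared the autumn and spring runs at their last readings:

order = ln(left-handed product, autumn / spring) / ln(reagent charge, autumn / spring) = 0.943

The objection was that this compares equal times, while the question holds conversion fixed. Each turnover uses one reagent, and the conversion asked for is counted on both substrates, so in this flask the reagent, the limiting reagent of the charge, loses a fixed amount by the moment asked about, which I call the look: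

reagent charged = 0.0720 M; reagent taken = 0.0240 M

charged / (charged − taken) = 1.50

I call this ratio the leverage: the charged amount over the charged amount minus what is taken by the look. With the amount taken held fixed, one percent more charge means a larger percentage more of what remains.

The same rule applied to the catalyst in this flask, if the impurity takes a fixed amount:

catalyst charged = 60.0 µM; impurity = 31 µM

leverage = 2.07

That figure had its own objection: it counts a finished titration, and in the autumn run left-handed product formed more slowly between the last two readings than between the two before, so in this flask the impurity might not have finished by the look. I also expected more reagent to reach the look sooner, with more catalyst alive. I therefore committed to a little below 2.07 for catalyst and a little above 1.50 for reagent.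

The forecast gave 1.4 for catalyst and 1.25 for reagent, both lower than my figures, and called its catalyst figure a guess: “This is a guess, since no run varied catalyst”.

The flask gave 1.8 for catalyst and 1.8 for reagent.

    reagent + free catalyst + right-handed substrate → free catalyst + right-handed product (k = 23900 M⁻² min⁻¹)
    reagent + free catalyst + left-handed substrate → free catalyst + left-handed product (k = 82200 M⁻² min⁻¹)
    free catalyst + added ligand ⇌ idle complex (K = 3100 M⁻¹, k = 13300 M⁻¹ min⁻¹)
    free catalyst + impurity → spent catalyst (k = 49100 M⁻¹ min⁻¹)

In the flask at 2.00 min, spent catalyst stood at 46.9% of the catalyst charged, with 9.26% of the impurity left. The flask's catalyst order lay below its leverage of 2.07, and its reagent order lay above its leverage of 1.50. On the spring charge, the reagent leverage comes to 2.00.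

(Readings and results were generated by integration for substances that don't exist; the scatter is artificial.)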